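**Retrosynthetic overview**

1. Sceptrin (29) ← diamine 27 + two 4-bromopyrrole-2-carbonyl units (both amides last). The second 2-aminoimidazole comes from the acetyl group at Cd (chlorination, amination, cyanamide). The amino group of the first comes from C2-lithiation/azidation of an imidazole carried from the start.
2. All-trans cyclobutane 12 ← cis-ester 11 by epimerisation of the single ester-bearing carbon.
3. Feature used: the cyclobutane bond Ca–Cb joins an imidazole-bearing carbon to a CH2N-bearing carbon. With one nitrogen between them these are C5 and C2 of a pyrrolidine, so 11 ← NH-pyrrolidine 8 by nitrogen deletion (1,1-diazene, loss of N2).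
4. Pyrrolidine 8 ← exo-selective copper-catalysed [3+2] cycloaddition of glycine imine 7 (from a sulfamoyl-protected imidazole-4-carbaldehyde) with enone 5.
5. Ring order: imidazole (bought) → pyrrolidine (step 4) → cyclobutane (step 5) → second imidazole (step 17); the pyrroles are bought.

Key step: step 5

Labels: in every cyclobutane Ca bears the original imidazole, Cb the ester-derived arm, Cc the ether-derived arm and Cd the acetyl-derived group (ring order Ca–Cb–Cc–Cd); the SMILES fix the absolute configuration.

Assumption: the (Sp) ligand in step 4 is written for the (2R,5S) series of 8; if the first run shows the opposite sense, the (Rp) ligand is used and nothing else changes.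

**Route**

Step 1
Reactants: 1 1H-imidazole-4-carbaldehyde
Product: 2 4-formyl-N,N-dimethyl-1H-imidazole-1-sulfonamide
Conditions: Me2NSO2Cl, Et3N, CH2Cl2, rt
Reagents that add atoms: N,N-dimethylsulfamoyl chloride, CN(C)S(=O)(=O)Cl
Why: N-sulfonylation of the imidazole; under amine hydrochloride equilibration the sulfamoyl group should settle on the nitrogen remote from the formyl group (1,4-isomer), where it later blocks that nitrogen in the key step and directs C2-lithiation.

Step 2
Reactants: 3 2-(benzyloxy)acetaldehyde; 4 1-(triphenylphosphoranylidene)propan-2-one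
Product: 5 (E)-5-(benzyloxy)pent-3-en-2-one
Conditions: CH2Cl2, rt
Reagents that add atoms: none
Why: Wittig olefination with a stabilised acyl ylide, which should give the (E)-enone.

Step 3
Reactants: 2 4-formyl-N,N-dimethyl-1H-imidazole-1-sulfonamide; 6 glycine methyl ester hydrochloride
Product: 7 methyl N-{(E)-[1-(dimethylsulfamoyl)-1H-imidazol-4-yl]methylidene}glycinate
Conditions: Et3N, MgSO4, CH2Cl2, rt
Reagents that add atoms: none
Why: Imine condensation driven by the drying agent, product used crude; the methyl ester is chosen because methoxide can later epimerise it without transesterification and LiBH4 can reduce it.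

Step 4
Reactants: 7 methyl N-{(E)-[1-(dimethylsulfamoyl)-1H-imidazol-4-yl]methylidene}glycinate; 5 (E)-5-(benzyloxy)pent-3-en-2-one
Product: 8 methyl (2R,3S,4S,5S)-4-acetyl-3-[(benzyloxy)methyl]-5-[1-(dimethylsulfamoyl)-1H-imidazol-4-yl]pyrrolidine-2-carboxylate (exo adduct)
Conditions: Cu(CH3CN)4PF6 (5 mol %), (Sp)-Fesulphos [Fe(C5H5)(C5H3(PPh2)(S-t-Bu))] (5.5 mol %), Et3N (20 mol %), THF, −10 °C
Reagents that add atoms: none
Why: Copper-catalysed asymmetric 1,3-dipolar cycloaddition of the N-metalated azomethine ylide (Michael–Mannich sequence): the glycine carbon adds to the enone β-carbon and the enolate closes on the imine carbon, so the CH2OBn arm sits next to the ester and the acetyl next to the imidazolyl carbon; the W-shaped chelated dipole sets C2/C5 cis, the (E)-enone sets C3/C4 trans, and the planar-chiral P,S ligand on monovalent copper shields one face of the dipole (absolute configuration) and is expected to steer the acyclic trans-enone into the exo approach, leaving acetyl trans to the imidazolyl group.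

Step 5
Reactants: 8 methyl (2R,3S,4S,5S)-4-acetyl-3-[(benzyloxy)methyl]-5-[1-(dimethylsulfamoyl)-1H-imidazol-4-yl]pyrrolidine-2-carboxylate
Product: 11 methyl (1R,2S,3R,4R)-3-acetyl-2-[(benzyloxy)methyl]-4-[1-(dimethylsulfamoyl)-1H-imidazol-4-yl]cyclobutane-1-carboxylate, via 1,1-diazene 9 (not isolated), via 1,4-diradical 10 (not isolated)
Conditions: PhI(OH)OTs (2.5 equiv), NH2CO2NH4 (8 equiv), CF3CH2OH, 80 °C
Reagents that add atoms: none
Why: Ammonia and the trivalent iodine reagent generate an iodonitrene that aminates the only N–H nitrogen of 8 to the 1,1-diazene 9, and loss of N2 leaves the singlet 1,4-diradical 10, whose ends are stabilised by the ester and by the imidazolyl ring. The closest known reaction type is the iodonitrene-mediated contraction of polysubstituted NH-pyrrolidines from azomethine ylide cycloadditions to cyclobutanes, applied here to a heteroaryl-substituted member of that class. The cyclobutane closes by radical–radical recombination between the former C5 and C2 of the pyrrolidine, which makes the Ca–Cb bond. Both stereocentres at the new bond are controlled by the pyrrolidine itself: the singlet diradical should recombine faster than the C–C bonds rotate, so the cis relation of imidazolyl and ester is carried over with retention, and Cc and Cd are not touched. The step needs amination at the ring nitrogen only and closure in preference to β-scission into two alkenes; the sulfamoyl group blocks one imidazole nitrogen and deactivates the other, ammonia should consume the oxidant faster than it can attack the ketone enol, and the two stabilising groups together with the cis-2,5 geometry favour closure.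

Step 6
Reactants: 11 methyl (1R,2S,3R,4R)-3-acetyl-2-[(benzyloxy)methyl]-4-[1-(dimethylsulfamoyl)-1H-imidazol-4-yl]cyclobutane-1-carboxylate
Product: 12 methyl (1S,2S,3R,4R)-3-acetyl-2-[(benzyloxy)methyl]-4-[1-(dimethylsulfamoyl)-1H-imidazol-4-yl]cyclobutane-1-carboxylate (all-trans)
Conditions: NaOMe (0.3 equiv), MeOH, rt
Reagents that add atoms: none
Why: Base-mediated epimerisation through the ester enolate under thermodynamic control: the ester, cis to both neighbours in 11, should move to the trans,trans position, while the acetyl-bearing carbon is already trans to both neighbours and Ca and Cc carry no acidic hydrogen.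

Step 7
Reactants: 12 methyl (1S,2S,3R,4R)-3-acetyl-2-[(benzyloxy)methyl]-4-[1-(dimethylsulfamoyl)-1H-imidazol-4-yl]cyclobutane-1-carboxylate
Product: 13 methyl (1S,2S,3R,4R)-2-[(benzyloxy)methyl]-4-[1-(dimethylsulfamoyl)-1H-imidazol-4-yl]-3-(2-methyl-1,3-dioxolan-2-yl)cyclobutane-1-carboxylate
Conditions: HOCH2CH2OH, p-TsOH·H2O (0.2 equiv), benzene, reflux (Dean–Stark)
Reagents that add atoms: ethylene glycol, OCCO
Why: Acid-catalysed ketalisation with azeotropic removal of water; the dioxolane masks the ketone against hydride in step 8 and organolithium in step 11.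

Step 8
Reactants: 13 methyl (1S,2S,3R,4R)-2-[(benzyloxy)methyl]-4-[1-(dimethylsulfamoyl)-1H-imidazol-4-yl]-3-(2-methyl-1,3-dioxolan-2-yl)cyclobutane-1-carboxylate
Product: 14 all-trans cyclobutane alcohol (Ca 1-(dimethylsulfamoyl)imidazol-4-yl; Cb CH2OH; Cc CH2OBn; Cd 2-methyl-1,3-dioxolan-2-yl)
Conditions: LiBH4, THF–MeOH, 0 °C → rt
Reagents that add atoms: none
Why: Chemoselective hydride reduction of the methyl ester to the primary alcohol; ketal, benzyl ether and sulfamoyl group should be inert to LiBH4.

Step 9
Reactants: 14 all-trans cyclobutane alcohol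
Product: 15 all-trans cyclobutane diol (Cb and Cc CH2OH; Cd dioxolane)
Conditions: H2 (1 atm), Pd(OH)2/C, EtOH, rt
Reagents that add atoms: none
Why: Hydrogenolysis of the benzyl ether, placed here because after step 11 a hydrogenation would reduce the azide.

Step 10
Reactants: 15 all-trans cyclobutane diol
Product: 16 bis(tert-butyldimethylsilyl) ether of 15
Conditions: TBSCl (2.5 equiv), imidazole (5 equiv), DMF, rt
Reagents that add atoms: tert-butyldimethylsilyl chloride, CC(C)(C)[Si](C)(C)Cl
Why: Silylation of both primary alcohols, so that the substrate for step 11 carries no acidic or electrophilic group.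

Step 11
Reactants: 16 bis(tert-butyldimethylsilyl) ether of 15
Product: 18 2-azidoimidazole bis-silyl ether ketal (N3 at imidazole C2 of 16), via 2-lithioimidazole 17 (not isolated)
Conditions: n-BuLi (1.05 equiv), THF, −78 °C; then TsN3, −78 °C → rt
Reagents that add atoms: 4-methylbenzenesulfonyl azide, Cc1ccc(cc1)S(=O)(=O)N=[N+]=[N-]
Why: Directed deprotonation at imidazole C2, the most acidic C–H (between both nitrogens and next to the sulfamoyl group), then electrophilic azide transfer from the sulfonyl azide, whose triazenide adduct expels sulfinate.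

Step 12
Reactants: 18 2-azidoimidazole bis-silyl ether ketal
Product: 19 all-trans keto diol (Ca 2-azido-1-(dimethylsulfamoyl)imidazol-4-yl; Cb and Cc CH2OH; Cd acetyl)
Conditions: 1 M HCl (aq), THF, rt
Reagents that add atoms: water, O
Why: Acid hydrolysis should remove both primary silyl ethers and the dioxolane in one operation; sulfamoyl group and azide tolerate dilute acid at rt, and the acetyl-bearing carbon stays in its preferred trans,trans position.

Step 13
Reactants: 19 all-trans keto diol
Product: 20 dimesylate of 19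
Conditions: MsCl (2.5 equiv), Et3N (3 equiv), CH2Cl2, 0 °C
Reagents that add atoms: methanesulfonyl chloride, CS(=O)(=O)Cl
Why: Sulfonylation of the two primary alcohols to leaving groups.

Step 14
Reactants: 20 dimesylate of 19
Product: 21 triazide ketone (Cb and Cc CH2N3; Cd acetyl)
Conditions: NaN3 (4 equiv), DMF, 60 °C
Reagents that add atoms: sodium azide, [Na+].[N-]=[N+]=[N-]
Why: SN2 displacement of the primary mesylates by azide, a weakly basic nucleophile that leaves the ketone alone; the nitrogen-rich triazide is to be kept in solution on small scale.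

Step 15
Reactants: 21 triazide ketone
Product: 22 chloromethyl ketone (Cd C(=O)CH2Cl)
Conditions: BnNMe3ICl2, THF, 60 °C
Reagents that add atoms: benzyltrimethylammonium dichloroiodate, C[N+](C)(C)Cc1ccccc1.Cl[I-]Cl
Why: Electrophilic α-chlorination through the enol; enolisation toward the methyl group is preferred because an enol double bond exocyclic to the cyclobutane is strained, and the azido- and sulfamoyl-substituted imidazole is too electron-poor for ring halogenation.

Step 16
Reactants: 22 chloromethyl ketone
Product: 23 α-(diformylamino) ketone (Cd C(=O)CH2N(CHO)2)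
Conditions: NaN(CHO)2, MeCN, 35 °C
Reagents that add atoms: sodium diformylamide, [Na+].O=C[N-]C=O
Why: SN2 substitution of the activated α-chloroketone by diformylamide, a Gabriel-type ammonia equivalent that prevents self-condensation of a free α-aminoketone.

Step 17
Reactants: 23 α-(diformylamino) ketone
Product: 25 triazide bearing 2-amino-1H-imidazol-5-yl at Cd, via aminoketone hydrochloride 24 (not isolated)
Conditions: HCl, MeOH, rt; evaporate; then NH2CN, H2O, pH 4.5, 95 °C
Reagents that add atoms: cyanamide, NC#N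
Why: Acid methanolysis of the formyl groups, then Marckwald-type condensation of the α-aminoketone salt with cyanamide (guanylation, cyclisation onto the ketone, dehydration) builds the second 2-aminoimidazole; the arms stay as azides so that no free alkylamine competes for cyanamide or for the ketone.

Step 18
Reactants: 25 triazide bearing 2-amino-1H-imidazol-5-yl at Cd
Product: 26 triamine (Ca 2-amino-1-(dimethylsulfamoyl)imidazol-4-yl; Cb and Cc CH2NH2; Cd 2-amino-1H-imidazol-5-yl)
Conditions: H2 (1 atm), Pd/C, MeOH, rt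
Reagents that add atoms: none
Why: Catalytic hydrogenation of all three azides to amines, done before any aryl bromide is present.

Step 19
Reactants: 26 triamine
Product: 27 all-trans 3,4-bis(aminomethyl)-1,2-bis(2-amino-1H-imidazol-5-yl)cyclobutane (isolated as its hydrochloride)
Conditions: 2 M HCl (aq), MeOH, 70 °C
Reagents that add atoms: none
Why: Acid hydrolysis of the N-sulfamoyl group; amines and 2-aminoimidazoles are protected as their salts under these conditions.

Step 20
Reactants: 27 diamine (hydrochloride); 28 1-(4-bromo-1H-pyrrol-2-yl)-2,2,2-trichloroethan-1-one (2.2 equiv in all; two equivalents are consumed, one per aminomethyl arm)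
Product: 29 sceptrin
Conditions: 28 (2.2 equiv), i-Pr2NEt, DMF, rt
Reagents that add atoms: 1-(4-bromo-1H-pyrrol-2-yl)-2,2,2-trichloroethan-1-one (the second equivalent of 28), O=C(c1cc(Br)c[nH]1)C(Cl)(Cl)Cl
Why: Twofold haloform-type acyl transfer from the trichloromethyl ketone, one equivalent to each of the two primary alkylamines with loss of chloroform each time; the amidine-like 2-aminoimidazole nitrogens are far less nucleophilic and should stay free, and no stereocentre is touched.

**Compound list**

1 | 1H-imidazole-4-carbaldehyde | O=Cc1c[nH]cn1 | starting material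
2 | 4-formyl-N,N-dimethyl-1H-imidazole-1-sulfonamide | CN(C)S(=O)(=O)n1cnc(C=O)c1 | intermediate
3 | 2-(benzyloxy)acetaldehyde | O=CCOCc1ccccc1 | starting material
4 | 1-(triphenylphosphoranylidene)propan-2-one | CC(=O)C=P(c1ccccc1)(c1ccccc1)c1ccccc1 | starting material
5 | (E)-5-(benzyloxy)pent-3-en-2-one | CC(=O)/C=C/COCc1ccccc1 | intermediate
6 | glycine methyl ester hydrochloride | COC(=O)CN.Cl | starting material
7 | methyl N-{(E)-[1-(dimethylsulfamoyl)-1H-imidazol-4-yl]methylidene}glycinate | CN(C)S(=O)(=O)n1cnc(/C=N/CC(=O)OC)c1 | intermediate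
8 | methyl (2R,3S,4S,5S)-4-acetyl-3-[(benzyloxy)methyl]-5-[1-(dimethylsulfamoyl)-1H-imidazol-4-yl]pyrrolidine-2-carboxylate | CN(C)S(=O)(=O)n1cnc(c1)[C@H]2N[C@@H](C(=O)OC)[C@@H](COCc3ccccc3)[C@@H]2C(C)=O | intermediate
9 | 1,1-diazene of 8 (exocyclic N on the ring nitrogen) | CN(C)S(=O)(=O)n1cnc(c1)[C@H]2[N+](=[N-])[C@@H](C(=O)OC)[C@@H](COCc3ccccc3)[C@@H]2C(C)=O | intermediate
10 | 1,4-diradical from 9 after loss of N2 | CN(C)S(=O)(=O)n1cnc(c1)[CH][C@@H](C(C)=O)[C@H](COCc2ccccc2)[CH]C(=O)OC | intermediate
11 | methyl (1R,2S,3R,4R)-3-acetyl-2-[(benzyloxy)methyl]-4-[1-(dimethylsulfamoyl)-1H-imidazol-4-yl]cyclobutane-1-carboxylate | CN(C)S(=O)(=O)n1cnc(c1)[C@H]2[C@@H](C(=O)OC)[C@@H](COCc3ccccc3)[C@@H]2C(C)=O | intermediate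
12 | methyl (1S,2S,3R,4R)-3-acetyl-2-[(benzyloxy)methyl]-4-[1-(dimethylsulfamoyl)-1H-imidazol-4-yl]cyclobutane-1-carboxylate (all-trans) | CN(C)S(=O)(=O)n1cnc(c1)[C@H]2[C@H](C(=O)OC)[C@@H](COCc3ccccc3)[C@@H]2C(C)=O | intermediate
13 | methyl (1S,2S,3R,4R)-2-[(benzyloxy)methyl]-4-[1-(dimethylsulfamoyl)-1H-imidazol-4-yl]-3-(2-methyl-1,3-dioxolan-2-yl)cyclobutane-1-carboxylate | CN(C)S(=O)(=O)n1cnc(c1)[C@H]2[C@H](C(=O)OC)[C@@H](COCc3ccccc3)[C@@H]2C4(C)OCCO4 | intermediate
14 | all-trans cyclobutane: Ca 1-(dimethylsulfamoyl)imidazol-4-yl; Cb CH2OH; Cc CH2OBn; Cd 2-methyl-1,3-dioxolan-2-yl | CN(C)S(=O)(=O)n1cnc(c1)[C@H]2[C@H](CO)[C@@H](COCc3ccccc3)[C@@H]2C4(C)OCCO4 | intermediate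
15 | all-trans cyclobutane diol: Cb and Cc CH2OH; Cd 2-methyl-1,3-dioxolan-2-yl | CN(C)S(=O)(=O)n1cnc(c1)[C@H]2[C@H](CO)[C@@H](CO)[C@@H]2C3(C)OCCO3 | intermediate
16 | bis(tert-butyldimethylsilyl) ether of 15 | CN(C)S(=O)(=O)n1cnc(c1)[C@H]2[C@H](CO[Si](C)(C)C(C)(C)C)[C@@H](CO[Si](C)(C)C(C)(C)C)[C@@H]2C3(C)OCCO3 | intermediate
17 | 2-lithioimidazole from 16 | CN(C)S(=O)(=O)n1c([Li])nc(c1)[C@H]2[C@H](CO[Si](C)(C)C(C)(C)C)[C@@H](CO[Si](C)(C)C(C)(C)C)[C@@H]2C3(C)OCCO3 | intermediate
18 | 2-azidoimidazole bis-silyl ether ketal (azido group at imidazole C2 of 16) | CN(C)S(=O)(=O)n1c(N=[N+]=[N-])nc(c1)[C@H]2[C@H](CO[Si](C)(C)C(C)(C)C)[C@@H](CO[Si](C)(C)C(C)(C)C)[C@@H]2C3(C)OCCO3 | intermediate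
19 | all-trans keto diol: Ca 2-azido-1-(dimethylsulfamoyl)imidazol-4-yl; Cb and Cc CH2OH; Cd acetyl | CN(C)S(=O)(=O)n1c(N=[N+]=[N-])nc(c1)[C@H]2[C@H](CO)[C@@H](CO)[C@@H]2C(C)=O | intermediate
20 | dimesylate of 19 | CN(C)S(=O)(=O)n1c(N=[N+]=[N-])nc(c1)[C@H]2[C@H](COS(C)(=O)=O)[C@@H](COS(C)(=O)=O)[C@@H]2C(C)=O | intermediate
21 | triazide ketone: Cb and Cc CH2N3; Cd acetyl | CN(C)S(=O)(=O)n1c(N=[N+]=[N-])nc(c1)[C@H]2[C@H](CN=[N+]=[N-])[C@@H](CN=[N+]=[N-])[C@@H]2C(C)=O | intermediate
22 | chloromethyl ketone: Cd C(=O)CH2Cl | CN(C)S(=O)(=O)n1c(N=[N+]=[N-])nc(c1)[C@H]2[C@H](CN=[N+]=[N-])[C@@H](CN=[N+]=[N-])[C@@H]2C(=O)CCl | intermediate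
23 | α-(diformylamino) ketone: Cd C(=O)CH2N(CHO)2 | CN(C)S(=O)(=O)n1c(N=[N+]=[N-])nc(c1)[C@H]2[C@H](CN=[N+]=[N-])[C@@H](CN=[N+]=[N-])[C@@H]2C(=O)CN(C=O)C=O | intermediate
24 | α-aminoketone hydrochloride: Cd C(=O)CH2NH2·HCl | CN(C)S(=O)(=O)n1c(N=[N+]=[N-])nc(c1)[C@H]2[C@H](CN=[N+]=[N-])[C@@H](CN=[N+]=[N-])[C@@H]2C(=O)CN.Cl | intermediate
25 | triazide bearing 2-amino-1H-imidazol-5-yl at Cd | CN(C)S(=O)(=O)n1c(N=[N+]=[N-])nc(c1)[C@H]2[C@H](CN=[N+]=[N-])[C@@H](CN=[N+]=[N-])[C@@H]2c3cnc(N)[nH]3 | intermediate
26 | triamine: Ca 2-amino-1-(dimethylsulfamoyl)imidazol-4-yl; Cb and Cc CH2NH2; Cd 2-amino-1H-imidazol-5-yl | CN(C)S(=O)(=O)n1c(N)nc(c1)[C@H]2[C@H](CN)[C@@H](CN)[C@@H]2c3cnc(N)[nH]3 | intermediate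
27 | all-trans 3,4-bis(aminomethyl)-1,2-bis(2-amino-1H-imidazol-5-yl)cyclobutane | Nc1ncc([C@H]2[C@H](CN)[C@@H](CN)[C@@H]2c2cnc(N)[nH]2)[nH]1 | intermediate
28 | 1-(4-bromo-1H-pyrrol-2-yl)-2,2,2-trichloroethan-1-one | O=C(c1cc(Br)c[nH]1)C(Cl)(Cl)Cl | starting material
29 | sceptrin, N-{[(1R,2S,3S,4R)-2,3-bis(2-amino-1H-imidazol-5-yl)-4-{[(4-bromo-1H-pyrrole-2-carbonyl)amino]methyl}cyclobutyl]methyl}-4-bromo-1H-pyrrole-2-carboxamide | Nc1ncc([C@H]2[C@H](CNC(=O)c3cc(Br)c[nH]3)[C@@H](CNC(=O)c3cc(Br)c[nH]3)[C@@H]2c2cnc(N)[nH]2)[nH]1 | target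

**Totals**

Total step count: 20. Longest linear sequence: 19 steps (from 1 through steps 1 and 3–20); step 2 is a one-step branch.

**Steps most likely to fail**

1. Step 5 (nitrogen deletion). The diazene may not be reached cleanly if the oxidant attacks the enolisable methyl ketone, if ammonia condenses with the ketone or strips the sulfamoyl group at 80 °C, or if the hot diradical fragments into two alkenes instead of closing. Fallback: setting out from 8, the N–N bond is made by substitution at nitrogen instead of nitrene transfer. Pyrrolidine 8 is treated with the anomeric amide N-(benzyloxy)-N-(pivaloyloxy)-4-(trifluoromethyl)benzamide in THF at 45 °C. Displacement of pivalate gives the N-(benzyloxy)-N-aroylhydrazine F1, which expels benzyl 4-(trifluoromethyl)benzoate by reductive elimination to give diazene 9 without oxidant, ammonia or strong heating. Loss of N2 and recombination bring the route back at 11.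

2. Step 4 (cycloaddition). The imidazole N3 can act as a third donor to copper and change the shape of the metalated dipole, which may cause leakage into the endo approach. Fallback: setting out from 7, the dipolarophile is changed to commercial methyl (E)-4-oxopent-2-enoate, so that relative configuration no longer has to be controlled. Any catalyst that fixes only the face of the dipole (for example AgOAc with a chiral phosphine) is used. The ketone, as the stronger acceptor, directs the glycine carbon to the ester-bearing alkene carbon and gives the pyrrolidine-2,3-diester F2. Nitrogen deletion under the conditions of step 5 gives the cyclobutane diester F3. NaOMe in MeOH then equilibrates all three carbonyl-bearing ring carbons, so either diastereomer converges on the all-trans diester F4. Ketalisation as in step 7 gives the dioxolane diester F5, and LiBH4 reduces both esters to diol 15, where the route is rejoined without benzyl ether or hydrogenolysis.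

3. Step 17 (second aminoimidazole). The heteroaryl azide may lose N2 during the 95 °C aqueous condensation, or the guanylated aminoketone may cyclise incompletely. Fallback: setting out from chloromethyl ketone 22, the ring is built at room temperature by alkylation and cyclodehydration with N-Boc-guanidine (NaI, DMF), which gives the Boc-protected aminoimidazole F6. Trifluoroacetic acid in CH2Cl2 at rt removes the carbamate and returns the route to 25.

**Further compounds**

F1 | step 5 | N-(benzyloxy)-N-[4-(trifluoromethyl)benzoyl]hydrazine formed at the ring nitrogen of 8 | CN(C)S(=O)(=O)n1cnc(c1)[C@H]2N(N(OCc3ccccc3)C(=O)c3ccc(cc3)C(F)(F)F)[C@@H](C(=O)OC)[C@@H](COCc3ccccc3)[C@@H]2C(C)=O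
F2 | step 4 | dimethyl (2R,5S)-4-acetyl-5-[1-(dimethylsulfamoyl)-1H-imidazol-4-yl]pyrrolidine-2,3-dicarboxylate (2,5-cis; C3/C4 trans, either face) | CN(C)S(=O)(=O)n1cnc(c1)[C@H]2N[C@@H](C(=O)OC)C(C(=O)OC)C2C(C)=O
F3 | step 4 | dimethyl 3-acetyl-4-[1-(dimethylsulfamoyl)-1H-imidazol-4-yl]cyclobutane-1,2-dicarboxylate (imidazolyl and adjacent ester cis; other two centres as in F2) | CN(C)S(=O)(=O)n1cnc(c1)[C@H]2[C@@H](C(=O)OC)C(C(=O)OC)C2C(C)=O
F4 | step 4 | all-trans dimethyl 3-acetyl-4-[1-(dimethylsulfamoyl)-1H-imidazol-4-yl]cyclobutane-1,2-dicarboxylate | CN(C)S(=O)(=O)n1cnc(c1)[C@H]2[C@H](C(=O)OC)[C@@H](C(=O)OC)[C@@H]2C(C)=O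
F5 | step 4 | all-trans dimethyl 4-[1-(dimethylsulfamoyl)-1H-imidazol-4-yl]-3-(2-methyl-1,3-dioxolan-2-yl)cyclobutane-1,2-dicarboxylate | CN(C)S(=O)(=O)n1cnc(c1)[C@H]2[C@H](C(=O)OC)[C@@H](C(=O)OC)[C@@H]2C3(C)OCCO3
F6 | step 17 | tert-butyl 2-amino-4-(cyclobutyl)imidazole-1-carboxylate analogue of 25 (Cd 2-amino-1-Boc-imidazol-4-yl) | CN(C)S(=O)(=O)n1c(N=[N+]=[N-])nc(c1)[C@H]2[C@H](CN=[N+]=[N-])[C@@H](CN=[N+]=[N-])[C@@H]2c3cn(C(=O)OC(C)(C)C)c(N)n3
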